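Labdane numbering is used. Everything rests on reading the formyl-bearing methine C8 of ring B (C5–C10) as the outcome of an oxidative 1,2-shift. C8 and C17 begin as the two alkene carbons of a cycloheptene, so ring B is carried as the seven-membered ring C5–C6–C7–(C17/C8)–C9–C10 until the last step. Thallium trinitrate then contracts this ring, pushes C17 out as the aldehyde carbon and sets C8 in one operation. Both possible shifts converge on one skeleton. The precursor is a trans-fused 6-7 bicycle that already carries the Z-enoate chain. Its cycloheptene stems from a strain-driven cyclopropanation/Cope sequence, and ring A from a Robinson annulation.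

Key step: step 10

Assumption: Rh2(R-PTAD)4 is taken to deliver the (1S,2R)-cyclopropane 5. If the sense of induction is the opposite, Rh2(S-PTAD)4 is used instead.

Step 1
Reactants: 1 methyl 3-oxopentanoate
Product: 2 methyl 2-diazo-3-oxopentanoate
Conditions: 4-acetamidobenzenesulfonyl azide, Et3N, MeCN, 0 °C → rt
Reagents that add atoms: 4-acetamidobenzenesulfonyl azide, CC(=O)Nc1ccc(cc1)S(=O)(=O)N=[N+]=[N-]
Why: Regitz diazo transfer onto the doubly activated methylene of a β-keto ester is a standard reaction and creates no stereocentre.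

Step 2
Reactants: 2 methyl 2-diazo-3-oxopentanoate
Product: 3 methyl (3Z)-3-(tert-butyldimethylsilyloxy)-2-diazopent-3-enoate
Conditions: TBSOTf, Et3N, CH2Cl2, 0 °C
Reagents that add atoms: tert-butyldimethylsilyl trifluoromethanesulfonate, CC(C)(C)[Si](C)(C)OS(=O)(=O)C(F)(F)F
Why: Soft enolisation and O-silylation (silyl enol ether formation) should give the Z enol ether, with the methyl group syn to oxygen and anti to the bulky diazoester carbon, which is the geometry the later boat-shaped Cope transition state tolerates.

Step 3
Reactants: 3 methyl (3Z)-3-(tert-butyldimethylsilyloxy)-2-diazopent-3-enoate; 4 (3E)-hexa-1,3,5-triene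
Product: 6 methyl (3R,4R)-2-(tert-butyldimethylsilyloxy)-4-ethenyl-3-methylcyclohepta-1,5-diene-1-carboxylate, via cis-divinylcyclopropane 5 (not isolated)
Conditions: Rh2(R-PTAD)4 (1 mol %), 4 (5 equiv), hexanes, −20 °C → rt, then 40 °C
Reagents that add atoms: none
Why: The donor/acceptor rhodium carbenoid cyclopropanates one terminal double bond of the triene with the dienyl group cis to the siloxypropenyl group, and the strained 5 then undergoes a Cope rearrangement through a boat transition state (formal [4+3] cycloaddition), so that the chiral carboxylate ligands fix C9 and the alkene geometries fix the cis C9/C10 relation.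

Step 4
Reactants: 6 methyl (3R,4R)-2-(tert-butyldimethylsilyloxy)-4-ethenyl-3-methylcyclohepta-1,5-diene-1-carboxylate
Product: 8 (2S,3R)-3-ethenyl-2-methylcyclohept-4-en-1-one, via β-keto ester 7 (not isolated)
Conditions: LiCl (3 equiv), H2O (5 equiv), DMSO, 140 °C
Reagents that add atoms: none
Why: Hot aqueous chloride first cleaves the silyl enol ether and then removes the ester by Krapcho dealkoxycarbonylation, the non-enolisable C9 is untouched, and C10 (α to the ketone) settles as the more stable trans epimer, whose configuration is erased again in step 5.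

Step 5
Reactants: 8 (2S,3R)-3-ethenyl-2-methylcyclohept-4-en-1-one; 9 pent-1-en-3-one
Product: 11 (4aS,5R)-5-ethenyl-1,4a-dimethyl-3,4,4a,5,8,9-hexahydro-2H-benzo[7]annulen-2-one, via Michael adduct 10 (not isolated)
Conditions: 9 (1.3 equiv), KOH (0.15 equiv), MeOH, −10 °C → rt; then NaOMe (0.5 equiv), MeOH, 60 °C
Reagents that add atoms: none
Why: In this Robinson annulation the more substituted enolate (C10), favoured under equilibrating conditions, adds to the enone from the face anti to the neighbouring C9 vinyl group, which sets the quaternary C10 with methyl and vinyl cis, and the aldol condensation of C4 onto the C5 ketone then closes ring A.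

Step 6
Reactants: 11 (4aS,5R)-5-ethenyl-1,4a-dimethyl-3,4,4a,5,8,9-hexahydro-2H-benzo[7]annulen-2-one
Product: 13 (4aS,5R,9aS)-5-ethenyl-1,1,4a-trimethyl-1,3,4,4a,5,8,9,9a-octahydro-2H-benzo[7]annulen-2-one, via lithium enolate 12 (not isolated)
Conditions: Li, NH3(l)–THF, t-BuOH (1 equiv), −78 → −33 °C; isoprene; MeI, −78 °C → rt
Reagents that add atoms: iodomethane, CI
Why: In this Birch-type reductive alkylation of the enone the β-carbanion at C5 is protonated anti to the C10 methyl group to give the trans ring fusion, the regiospecific enolate is methylated at C4 to complete the gem-dimethyl group, and the isolated double bonds are not reduced.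

Step 7
Reactants: 13 (4aS,5R,9aS)-5-ethenyl-1,1,4a-trimethyl-1,3,4,4a,5,8,9,9a-octahydro-2H-benzo[7]annulen-2-one
Product: 14 (2R,4aS,5R,9aS)-5-ethenyl-1,1,4a-trimethyl-2,3,4,4a,5,8,9,9a-octahydro-1H-benzo[7]annulen-2-ol
Conditions: NaBH4, MeOH, 0 °C
Reagents that add atoms: none
Why: Borohydride reduction of the 4,4-dimethyl ketone should proceed by axial hydride attack from the face opposite the two axial methyl groups (on C4 and C10), giving the equatorial C3 alcohol.

Step 8
Reactants: 15 methyl but-2-ynoate
Product: 16 methyl (2Z)-3-iodobut-2-enoate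
Conditions: NaI, AcOH, 110 °C
Reagents that add atoms: sodium iodide, [Na+].[I-]
Why: Conjugate hydroiodination of the ynoate (iodide addition followed by protonation, net anti addition of HI) gives the Z β-iodoenoate with iodine cis to the ester.

Step 9
Reactants: 14 (2R,4aS,5R,9aS)-5-ethenyl-1,1,4a-trimethyl-2,3,4,4a,5,8,9,9a-octahydro-1H-benzo[7]annulen-2-ol; 16 methyl (2Z)-3-iodobut-2-enoate
Product: 18 methyl (2Z)-5-[(2R,4aS,5R,9aS)-2-hydroxy-1,1,4a-trimethyl-2,3,4,4a,5,8,9,9a-octahydro-1H-benzo[7]annulen-5-yl]-3-methylpent-2-enoate, via bis-borane 17 (not isolated)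
Conditions: 9-BBN (2.2 equiv), THF, 0 °C → rt; then 16, Pd(dppf)Cl2 (5 mol %), Ph3As, Cs2CO3, DMF–H2O, rt
Reagents that add atoms: none
Why: 9-BBN (one equivalent is held by the C3 hydroxyl as a borinate and released on work-up) hydroborates the monosubstituted vinyl group much faster than the hindered cis-disubstituted ring alkene and places boron on C12, and the B-alkyl Suzuki–Miyaura coupling keeps the geometry of the Z iodide, which gives the Z trisubstituted enoate.

Step 10
Reactants: 18 methyl (2Z)-5-[(2R,4aS,5R,9aS)-2-hydroxy-1,1,4a-trimethyl-2,3,4,4a,5,8,9,9a-octahydro-1H-benzo[7]annulen-5-yl]-3-methylpent-2-enoate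
Product: 21 methyl (2Z)-5-[(1R,2S,4aS,6R,8aS)-2-formyl-6-hydroxy-5,5,8a-trimethyldecahydronaphthalen-1-yl]-3-methylpent-2-enoate, via oxythallation adduct 19 (not isolated), via dimethyl acetal 20 (not isolated)
Conditions: Tl(NO3)3·3H2O (1.1 equiv), MeOH, −20 → 0 °C; filtration; then 1 M HCl, THF, rt
Reagents that add atoms: water, O; methanol, CO (its methoxy groups occur only in 19 and 20)
Why: Trivalent thallium adds to the only electron-rich double bond (the ring alkene between C9 and C7; the enoate is inert) from the face anti to the axial C10 methyl group, and methanol opens the thallonium ion anti to give 19 or its regioisomer. Heterolysis of the weak C–Tl bond is assisted by the antiperiplanar ring bond, so C9 (or C7 from the regioisomer) shifts to the thallium-bearing carbon with inversion while the methoxy-bearing carbon leaves the ring as an oxocarbenium ion that methanol traps as acetal 20; this is a seven-to-six ring contraction in which no new ring is closed, and the closest known reaction type is the thallium trinitrate rearrangement of cyclohexene and cycloheptene to the ring-contracted carbaldehyde acetals. Both regioisomeric adducts give the same constitution because the alkene is flanked by C9 and C7, so no regiocontrol is needed. C9 migrates with retention, and C8 is set by the anti shift, which leaves C17 on the face from which thallium came, that is equatorial and trans to the C9 chain; the acid hydrolysis of 20 passes through the enolisable aldehyde, so the diequatorial arrangement is also the thermodynamic one. The selectivity needed is carbon shift over hydride shift and over plain dimethoxylation, which the antiperiplanar alignment of the ring bonds in the anti adduct and the high migratory aptitude of the tertiary C9 should secure.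

Compound list
1 | methyl 3-oxopentanoate | CCC(=O)CC(=O)OC | starting material
2 | methyl 2-diazo-3-oxopentanoate | CCC(=O)C(=[N+]=[N-])C(=O)OC | intermediate
3 | methyl (3Z)-3-(tert-butyldimethylsilyloxy)-2-diazopent-3-enoate | C/C=C(\O[Si](C)(C)C(C)(C)C)C(=[N+]=[N-])C(=O)OC | intermediate
4 | (3E)-hexa-1,3,5-triene | C=C/C=C/C=C | starting material
5 | methyl (1S,2R)-2-[(1E)-buta-1,3-dien-1-yl]-1-[(1Z)-1-(tert-butyldimethylsilyloxy)prop-1-en-1-yl]cyclopropane-1-carboxylate (dienyl cis to siloxypropenyl) | COC(=O)[C@@]1(/C(O[Si](C)(C)C(C)(C)C)=C/C)C[C@@H]1/C=C/C=C | intermediate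
6 | methyl (3R,4R)-2-(tert-butyldimethylsilyloxy)-4-ethenyl-3-methylcyclohepta-1,5-diene-1-carboxylate (methyl and vinyl cis) | COC(=O)C1=C(O[Si](C)(C)C(C)(C)C)[C@H](C)[C@H](C=C)C=CC1 | intermediate
7 | methyl (3R,4R)-4-ethenyl-3-methyl-2-oxocyclohept-5-ene-1-carboxylate (C1 labile) | C=C[C@@H]1C=CCC(C(=O)OC)C(=O)[C@@H]1C | intermediate
8 | (2S,3R)-3-ethenyl-2-methylcyclohept-4-en-1-one (trans) | C=C[C@@H]1C=CCCC(=O)[C@H]1C | intermediate
9 | pent-1-en-3-one (ethyl vinyl ketone) | CCC(=O)C=C | starting material
10 | (2S,3R)-3-ethenyl-2-methyl-2-(3-oxopentyl)cyclohept-4-en-1-one (methyl and vinyl cis) | C=C[C@@H]1C=CCCC(=O)[C@@]1(C)CCC(=O)CC | intermediate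
11 | (4aS,5R)-5-ethenyl-1,4a-dimethyl-3,4,4a,5,8,9-hexahydro-2H-benzo[7]annulen-2-one | C=C[C@@H]1C=CCCC2=C(C)C(=O)CC[C@@]12C | intermediate
12 | lithium enolate (C3–O, C3=C4) of the trans-fused 4-monomethyl ketone | [Li+].C=C[C@@H]1C=CCC[C@@H]2C(C)=C([O-])CC[C@@]12C | intermediate
13 | (4aS,5R,9aS)-5-ethenyl-1,1,4a-trimethyl-1,3,4,4a,5,8,9,9a-octahydro-2H-benzo[7]annulen-2-one (trans-fused) | C=C[C@@H]1C=CCC[C@@H]2C(C)(C)C(=O)CC[C@@]12C | intermediate
14 | (2R,4aS,5R,9aS)-5-ethenyl-1,1,4a-trimethyl-2,3,4,4a,5,8,9,9a-octahydro-1H-benzo[7]annulen-2-ol (equatorial OH) | C=C[C@@H]1C=CCC[C@@H]2C(C)(C)[C@H](O)CC[C@@]12C | intermediate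
15 | methyl but-2-ynoate | CC#CC(=O)OC | starting material
16 | methyl (2Z)-3-iodobut-2-enoate | COC(=O)/C=C(/C)I | intermediate
17 | C12 B-alkyl-9-BBN of 14 with the C3 oxygen held as its 9-BBN borinate | B1(C2CCCC1CCC2)CC[C@@H]3C=CCC[C@@H]4C(C)(C)[C@H](OB5C6CCCC5CCC6)CC[C@@]34C | intermediate
18 | methyl (2Z)-5-[(2R,4aS,5R,9aS)-2-hydroxy-1,1,4a-trimethyl-2,3,4,4a,5,8,9,9a-octahydro-1H-benzo[7]annulen-5-yl]-3-methylpent-2-enoate | COC(=O)/C=C(/C)CC[C@@H]1C=CCC[C@@H]2C(C)(C)[C@H](O)CC[C@@]12C | intermediate
19 | anti oxythallation adduct of 18 (methoxy on the carbon next to C9, dinitratothallio group on the carbon next to C7 and anti to the C10 methyl) | COC(=O)/C=C(/C)CC[C@@H]1[C@H](OC)[C@@H]([Tl](O[N+](=O)[O-])O[N+](=O)[O-])CC[C@@H]2C(C)(C)[C@H](O)CC[C@@]12C | intermediate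
20 | dimethyl acetal of 21 | COC(=O)/C=C(/C)CC[C@@H]1[C@@H](C(OC)OC)CC[C@@H]2C(C)(C)[C@H](O)CC[C@@]12C | intermediate
21 | methyl (2Z)-5-[(1R,2S,4aS,6R,8aS)-2-formyl-6-hydroxy-5,5,8a-trimethyldecahydronaphthalen-1-yl]-3-methylpent-2-enoate | COC(=O)/C=C(/C)CC[C@@H]1[C@@H](C=O)CC[C@@H]2C(C)(C)[C@H](O)CC[C@@]12C | target

Total step count: 10. Longest linear sequence: 9 (steps 1–7, 9, 10).

Steps most likely to fail

1. Step 10. A hydride shift could compete with the carbon shift. Methanol could capture the organothallium centre before any shift. Allylic oxidation could erode the contraction.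
The fallback separates oxygen delivery from the shift. It sets out from 18. mCPBA in CH2Cl2 at 0 °C epoxidises only the electron-rich ring alkene, from the face anti to the C10 methyl group, to give the epoxide F1. BF3·OEt2 in CH2Cl2 at −78 °C then triggers a Meinwald rearrangement in which C9 or C7 enters anti to the breaking C–O bond. A short treatment with dilute acid equilibrates C8, and the route is rejoined at 21.

2. Step 5. The Michael addition could occur through the less hindered C6 enolate. The vinyl ketone could polymerise under base. Facial selectivity at C10 could be poor.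
The fallback replaces the enolate by a neutral secondary enamine. It sets out from 8, which is condensed with benzylamine (toluene, molecular sieves) to the imine F2. The more substituted enamine tautomer of F2 adds to 9 in THF at rt, anti to the vinyl group, to give the imine F3. Aqueous acetic acid hydrolyses F3, and the route is rejoined at 10, which is closed with NaOMe as in step 5.

3. Step 3. The methyl group on the carbenoid terminus could slow the Cope rearrangement or lower the enantioselectivity. A second cyclopropanation of the product could also intervene.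
The fallback brings the methyl group in after the cycloaddition. Commercial methyl acetoacetate is converted by diazo transfer into methyl 2-diazo-3-oxobutanoate F4. Silylation with TBSOTf/Et3N gives the parent siloxyvinyldiazoacetate F5. Setting out from 4, the same cyclopropanation/Cope sequence with F5, catalysed by whichever Rh2(PTAD)4 antipode sets the configuration drawn, gives the cycloheptadiene F6. Dilute HCl in THF releases the β-keto ester F7. Its dianion (NaH, then n-BuLi, THF, 0 °C) is methylated by MeI at the γ-carbon C10. The route is rejoined at 7, whose C10 configuration is inconsequential.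

Further compounds
F1 | step 10 | epoxide of 18 on the ring alkene, oxygen anti to the C10 methyl group | COC(=O)/C=C(/C)CC[C@@H]1[C@H]4O[C@H]4CC[C@@H]2C(C)(C)[C@H](O)CC[C@@]12C
F2 | step 5 | N-benzyl imine of 8 | C=C[C@@H]1C=CCCC(=NCc2ccccc2)[C@H]1C
F3 | step 5 | N-benzyl imine (ring carbonyl) of 10 | C=C[C@@H]1C=CCCC(=NCc2ccccc2)[C@@]1(C)CCC(=O)CC
F4 | step 3 | methyl 2-diazo-3-oxobutanoate | CC(=O)C(=[N+]=[N-])C(=O)OC
F5 | step 3 | methyl 3-(tert-butyldimethylsilyloxy)-2-diazobut-3-enoate | C=C(O[Si](C)(C)C(C)(C)C)C(=[N+]=[N-])C(=O)OC
F6 | step 3 | methyl (4R)-2-(tert-butyldimethylsilyloxy)-4-ethenylcyclohepta-1,5-diene-1-carboxylate | COC(=O)C1=C(O[Si](C)(C)C(C)(C)C)C[C@H](C=C)C=CC1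
F7 | step 3 | methyl (4R)-4-ethenyl-2-oxocyclohept-5-ene-1-carboxylate | C=C[C@@H]1C=CCC(C(=O)OC)C(=O)C1
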